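Amounts come first: you want the J standing in a flask of 5.0 mM solid D and 1.10 equiv of L at 8.0 min.

| setting | Wednesday's | Monday's | Tuesday's | flask |
|---|---|---|---|---|
| D | 2.5 mM | 10 mM | 5 mM | 5.0 mM |
| L | 1.1 equiv | 1.1 equiv | 0.55 equiv | 1.10 equiv |
| remark | run made earlier | run made earlier | run made earlier |  |
| time |  |  |  | 8.0 min |

- Wednesday's (time / min: J / %, X / %): 0.417: 7.5, 18.1; 0.667: 13.0, 19.5; 1.00: 19.4, 19.3; 2.00: 29.1, 5.8; 3.00: 30.4, 0.9; 5.00: 30.8, 0
- Monday's (time / min: J / %, X / %): 0.417: 5.7, 2.4; 0.667: 7.9, 2.8; 1.00: 10.5, 2.9; 2.00: 23.4, 3.5; 3.00: 33.4, 4.2; 5.00: 47.9, 3.3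
- Tuesday's (time / min: J / %, X / %): 0.417: 3.5, 9.1; 0.667: 6.7, 9.8; 1.33: 11.6, 9.3; 2.50: 19.2, 10.3; 5.00: 24.3, 1.0

(readings scatter by 0.5 percentage points)

- percent here means D units held: one E counts as two
- D is a solid; its amount is given per volume of the solution
- what was read earlier has a scatter of 0.5 percentage points, one standard deviation
- what may be going on: 2 X -> E; J <-> G; L -> Q; D <-> X; L <-> Z; X + L -> J
- at the start none of D is in solution
- X means what is dissolved; the solid is not counted in it

- winter: doubling the dissolution coefficient of D, all else as stated
- dusk: doubling the solubility of D, all else as stated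
- noon: doubling the amount of L, all else as stated

- the J standing at 8.0 min, as a percentage of the D charged
- concentration of X in solution at 50 s, in percent of saturation
- the change that raises the amount of J at 8.0 min, in percent of the D charged most ("none" if none brings more than 2 percentage points) (winter / dusk / noon / none)
- amount of J at 8.0 min, in percent of the D charged, after winter

My own reckoning freezes what stays level while solid lasts. In Wednesday's run [X] reads 0.488 mM at 0.667 min and 0.482 mM at 1.00 min, then falls to 0.145 mM at 2.00 min. So I put the end of the solid in Wednesday's run midway between those two times, at 1.50 min, which as an estimate gives a feed of 1.67 mM min⁻¹, and I hold that feed for the other flasks. From 0.417 min to 1.00 min, the readings of J climb at 0.510 mM min⁻¹ in Wednesday's run and 0.823 mM min⁻¹ in Monday's, faster in the run with more L and more D. This flask's L charge lies midway on a log scale between those two runs, so I take the geometric mean, 0.648 mM min⁻¹.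

The bench rule holds pace and feed level for the same time, so that their ratio is taken as the share of D that ends as J. For this flask that catch ratio, J pace over feed (a selectivity toward J), is 38.9%. The rule needs feed times time over charge above one. This flask has 2.67, but Monday's run, at its last reading, has 0.833, and its J is still climbing from 33.4% to 47.9%.

The forecast says J 44%, X at 28% of saturation, noon as the best change, and J 36% after winter, with “More L helps, so noon is best”; its J stands 5.1 percentage points above mine.

The flask gives J 40.0%, X at 36.0% of saturation, noon as the best change (up 15 points), and J 36.5% after winter, so the forecast's share of saturation is 8 points low.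

    2 X → E (k = 35.0 M⁻¹ s⁻¹)
    J ⇌ G (K = 0.510, k = 0.0290 s⁻¹)
    L → Q (k = 4.70 × 10⁻⁵ s⁻¹)
    D ⇌ X, rate k4*(cs4 - [X]) while solid is left; crystals form when [X] > cs4 (solubility = 1.10 mM, k = 0.0440 s⁻¹)
    L ⇌ Z (K = 0.310, k = 0.0760 s⁻¹)
    X + L → J (k = 14.0 M⁻¹ s⁻¹)

The catch ratio for this flask falls 1.1 points short of the simulated J. Take the neighbouring flask with 4.40 equiv, 4.00 times the L: the step from Wednesday's to Monday's L has the same factor, though D moved with it there, so I take the pace as multiplied by 1.61, and with the feed held the ratio becomes 62.8%. That neighbour holds J at 62.5%, with D at 0%.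

The readings were computed with made-up constants, and the scatter is random.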